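Late in the north run the two substrates flatten, so I start from there.

all flasks: left-handed substrate 0.019 M; right-handed substrate 0.019 M; precatalyst 3.2 mM

| flask | partner | free catalyst | remark | time |
|---|---|---|---|---|
| north | 0.053 M | 1.5 mM | run made earlier |  |
| south | 0.084 M | 1.5 mM | run made earlier |  |
| north-west | 0.038 M | 0.75 mM | run made earlier |  |
| flask | 0.0380 M | 1.5 mM |  | 4.0 d |

- north (time / d: left-handed substrate / %, right-handed substrate / %): 0.250: 45.3, 45.8; 0.417: 43.3, 44.0; 0.625: 42.2, 41.9; 0.833: 40.4, 40.7; 1.25: 38.4, 38.4; 2.00: 37.0, 36.6; 3.00: 35.7, 34.9
- south (time / d: left-handed substrate / %, right-handed substrate / %): 0.500: 38.8, 39.7; 0.833: 36.5, 36.4; 1.25: 33.7, 34.0; 1.67: 31.9, 32.2; 2.50: 30.7, 30.6; 3.00: 29.0, 29.6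
- north-west (time / d: left-handed substrate / %, right-handed substrate / %): 0.625: 45.9, 45.8; 1.25: 44.4, 44.4; 2.08: 42.3, 42.4; 2.50: 42.1, 42.1; 3.00: 41.4, 42.0

(each reading ± 0.3 percentage points)

- part of the left-handed substrate and right-handed substrate charged together that has reacted at 4.0 d
- excess of left-handed product over right-handed product in the product at 4.0 d
- excess of right-handed substrate over left-handed substrate among what is left of the two at 4.0 d

- free catalyst is single-handed; left-handed substrate and right-handed substrate are mirror images of each other, charged as a racemate, each of them at the stated concentration
- steps under discussion: partner + free catalyst + left-handed substrate -> free catalyst + left-handed product; partner + free catalyst + right-handed substrate -> free catalyst + right-handed product; left-handed substrate + racemization catalyst <-> right-handed substrate + racemization catalyst; 2 free catalyst -> spent catalyst; partner + precatalyst -> racemization catalyst + spent reagent; 2 partner -> homo dimer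
- an excess is below zero if the other one leads

What do you read at late times? I take the reach: ln(substrate charged / substrate left), the time integral of a pseudo-first-order constant. In the north run it is 0.264 at 1.25 d and 0.348 at 3.00 d.

How does it go on? If free catalyst dies in pairs, c(free catalyst) falls late as one over time, so the reach grows with ln(time). That line gives the north run 0.376 at 4.0 d.

How do you carry it to another charge? I take the rate to go with c(partner), so I divide by the charge. This gives the reach per molar partner 7.09 M⁻¹: reach at 4.0 d over charged c(partner). At 3.00 d the north run reads 6.57 M⁻¹ and the south run 6.36 M⁻¹.

And the new flask? Its reach comes to 0.269, so I reckon a conversion of 23.6%.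

But this flask has less partner per substrate. Doesn't that hurt? I put the answer back. Each product takes one partner, so the flask's product takes 23.6% of its partner. The north run's takes 22.5%, less. Scaling by mean partner left, the second round gives reach 0.268 and conversion 23.5%. I commit to that.

And the excesses? In the north run the right-handed substrate leads by 0.7 percentage points at 0.417 d, and the left-handed substrate by 0.8 points at 3.00 d. The lead changes hands, with a scatter of 0.3 points per reading, so I read the excess of right-handed substrate as near zero. For the excess of left-handed product I give no figure.

The forecast gives a conversion of 24%, a little above mine, an excess of left-handed product of 40% and an excess of right-handed substrate of 0.3%, and says: “Equal substrates mean either fast racemization or an unselective catalyst”.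

The flask gives a conversion of 24.5%, an excess of left-handed product of 27.6% and an excess of right-handed substrate of 0.0176%.

    partner + free catalyst + left-handed substrate → free catalyst + left-handed product (k = 0.0940 M⁻² s⁻¹)
    partner + free catalyst + right-handed substrate → free catalyst + right-handed product (k = 0.0530 M⁻² s⁻¹)
    left-handed substrate + racemization catalyst ⇌ right-handed substrate + racemization catalyst, rate k3*[racemization catalyst]*[left-handed substrate] forward; the back reaction follows from the equilibrium constant (k = 0.0510 M⁻¹ s⁻¹)
    2 free catalyst → spent catalyst (k = 0.00670 M⁻¹ s⁻¹)
    partner + precatalyst → racemization catalyst + spent reagent (k = 7.10 × 10⁻⁴ M⁻¹ s⁻¹)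
    2 partner → homo dimer (k = 3.30 × 10⁻⁵ M⁻¹ s⁻¹)

This flask's reach per molar partner comes to 7.40 M⁻¹, against the carried 7.09 M⁻¹. With 0.065 M of partner, the carried value gives 36.9%, and that neighbour flask gives 36.3%. In the recipe flask at 4.00 d, the half-life of left-handed substrate by its catalysed step is 31 d, longer than the 4.0 d elapsed, with free catalyst at 12.6% of its charge. That flask holds 37.7% of left-handed substrate then, and 34.4% at 40.0 d.

(The readings stem from a simulated flask for an exercise; noise was put on by code.)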